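(All runs are calculated for substances that don't exist; the scatter is artificial.)

| flask | starting material | partner | protic impurity | remark | time |
|---|---|---|---|---|---|
| zeta | 0.10 M | 0.093 M | 0.010 M | run made earlier |  |
| alpha | 0.10 M | 0.13 M | 0.010 M | run made earlier |  |
| autumn | 0.10 M | 0.100 M | 0.0100 M |  | 3.0 min |
| dawn | 0.10 M | 0.150 M | 0.0100 M |  | 3.0 min |

| run | time / s | over-reaction product / % | open intermediate / % | target / % | starting material / % |
|---|---|---|---|---|---|
| zeta | 10.0 | 0 | 8 | 6 | 87 |
| zeta | 15.0 | 0 | 13 | 3 | 81 |
| zeta | 25.0 | 1 | 15 | 9 | 72 |
| zeta | 50.0 | 6 | 25 | 7 | 52 |
| zeta | 90.0 | 13 | 32 | 15 | 31 |
| alpha | 10.0 | 0 | 11 | 3 | 88 |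
| alpha | 15.0 | 2 | 13 | 4 | 83 |
| alpha | 25.0 | 1 | 15 | 8 | 71 |
| alpha | 50.0 | 6 | 21 | 16 | 52 |
| alpha | 90.0 | 19 | 24 | 19 | 34 |

(scatter of a reading: 1.5 percentage points)

- the analysis behind the earlier runs scatters by 1.5 percentage points, standard deviation

- which of these there is most of at the end, counted by the starting material in it, autumn (target / starting material / over-reaction product / open intermediate)
- which of these there is most of at the end, counted by the starting material in it, dawn (target / starting material / over-reaction product / open intermediate)
- the largest of these amounts at the end, in percent of the starting material charged, autumn
- the largest of these amounts at the end, in percent of the starting material charged, dawn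

**First instants.** The amounts showed over-reaction product coming late: at 10.0 s the zeta run held 8% open intermediate and 0% over-reaction product. The starting material then fell alike in both runs, to 31% in zeta and 34% in alpha at 90.0 s, so I let its loss ignore partner.

**The middle.** At that last reading I counted the partner share, the part of the charged partner found in products, one partner per target and two per over-reaction product. It read 44.1% in zeta and 43.8% in alpha, although alpha carried more partner, so I took the spending as pseudo-first-order in partner, with a mean share of 44.0%.

**The end.** Doubling the time squares what remains, which gave me a share of 68.6% at 3.0 min and a budget, the share times the equivalents of partner, of 68.6% for autumn and 103% for dawn. I held target at alpha's last reading of 19%, and the rest of each budget, halved, gave over-reaction product 24.8% in autumn and 42.0% in dawn. Squaring the mean remainder left 10.6% starting material, and I set the protic impurity's charge, 10.0% of the starting material, as the ceiling of the unseen loss. The remainder was open intermediate: 35.6% in autumn, above its over-reaction product, and 18.5% in dawn, below it.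

**The forecast.** It named open intermediate at 30% for autumn and over-reaction product at 44% for dawn, saying “Autumn runs short of partner”. My autumn figure for open intermediate stood higher than its 30% and my dawn figure for over-reaction product lower than its 44%, with the same two names.

**The flask.** Autumn ended with open intermediate at 34.4% and dawn with over-reaction product at 42.7%, the two names of the forecast. The partner share came to 70.5% in autumn and 70.0% in dawn, against my 68.6%.

    starting material → open intermediate (k = 0.0110 /s)
    partner → second intermediate (k = 0.00490 /s)
    open intermediate + second intermediate → target (k = 10.0 /M/s)
    starting material + protic impurity → quenched substrate (k = 0.350 /M/s)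
    second intermediate → side product (k = 0.0240 /s)
    partner + target → over-reaction product (k = 0.220 /M/s)

**A neighbour.** Dawn's recipe with 0.25 M of starting material had 0.600 equivalents of partner, so my share gave a budget of 41.2%. That flask's products, counted in partner as before, held 46.1%, a share of 76.8%, with over-reaction product at 18.8% and open intermediate at 55.6%.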